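**Retrosynthetic overview**

- The target is cut back to a pentamethoxy lactone-bridged flavone (a chromeno[4,3-b]chromene-6,7-dione). The lactone carbonyl carbon is later lost as CO2 and the bridging oxygen becomes the 2'-methoxy oxygen.
- The lactone comes from 6-bromo-2,3-dimethoxyphenyl 5,7,8-trimethoxychromone-3-carboxylate by palladium-catalysed arylation of C2–H, which forms the C2–C1' bond.
- The strategy rests on this feature: O2' of ring B is ortho to C1', and C3 of the pyranone ring carries only hydrogen in the target. A disposable C3 carboxyl esterified to O2' therefore holds C1'–Br over C2–H.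
- The ester is assembled from the chromone-3-carboxylic acid (from 3,4,5-trimethoxyphenol) and 6-bromo-2,3-dimethoxyphenol (from 4-bromoveratrole).
- Ring order: rings A and B are bought, the pyranone ring C is built by a Vilsmeier–Haack reaction, and the lactone ring closes in the key step and is then opened and excised.

Key step: step 7

Assumption: the target has no stereocentre, and all reagents other than compounds 1 and 8 are taken as commercial.

**Route**

Step 1
Reactants: 1 3,4,5-trimethoxyphenol
Product: 2 1,2,3,5-tetramethoxybenzene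
Conditions: MeI, K2CO3, acetone, reflux
Reagents that add atoms: iodomethane, CI
Why: Williamson O-methylation of a phenoxide, which has no competing site.

Step 2
Reactants: 2 1,2,3,5-tetramethoxybenzene
Product: 4 1-(2-hydroxy-3,4,6-trimethoxyphenyl)ethanone, via 2,3,4,6-tetramethoxyacetophenone 3 (not isolated)
Conditions: AcCl, AlCl3, Et2O, 0 °C → reflux; aq. HCl work-up
Reagents that add atoms: acetyl chloride, CC(=O)Cl
Why: Friedel–Crafts acylation at one of the two equivalent free positions is followed by chelation-assisted ortho-demethylation, in which AlCl3 should cleave the methoxy group that is held between the new carbonyl and the 3-methoxy group and twisted out of the ring plane.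

Step 3
Reactants: 4 1-(2-hydroxy-3,4,6-trimethoxyphenyl)ethanone
Product: 6 5,7,8-trimethoxy-4-oxo-4H-chromene-3-carbaldehyde, via chromon-3-ylmethylidene(dimethyl)iminium chloride 5 (not isolated)
Conditions: POCl3, DMF, 0 → 55 °C; then ice–water
Reagents that add atoms: N,N-dimethylformamide, CN(C)C=O; water, O
Why: Vilsmeier–Haack double formylation of the acetyl methyl group with ring closure by the ortho phenol is the standard synthesis of 3-formylchromones, and the O-derivatised phenol should damp formylation at the free ring position.

Step 4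
Reactants: 6 5,7,8-trimethoxy-4-oxo-4H-chromene-3-carbaldehyde
Product: 7 5,7,8-trimethoxy-4-oxo-4H-chromene-3-carboxylic acid
Conditions: NaClO2, NaH2PO4, 2-methyl-2-butene, t-BuOH–THF–H2O, 0 °C → rt
Reagents that add atoms: sodium chlorite, [Na+].[O-]Cl=O
Why: Pinnick oxidation at mildly acidic pH spares the base-sensitive pyranone ring, and the alkene scavenger should intercept HOCl before it chlorinates the electron-rich ring A.

Step 5
Reactants: 8 4-bromo-1,2-dimethoxybenzene
Product: 11 6-bromo-2,3-dimethoxyphenol, via (6-bromo-2,3-dimethoxyphenyl)lithium 9 (not isolated), via dimethyl (6-bromo-2,3-dimethoxyphenyl)boronate 10 (not isolated)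
Conditions: LiN(iPr)2, THF, −78 °C; B(OMe)3, −78 → 0 °C; AcOH, 30% H2O2, 0 °C → rt
Reagents that add atoms: hydrogen peroxide, OO
Why: Directed ortho-metalation with a lithium amide removes the most acidic proton, between OMe and Br, without bromine–lithium exchange, and borylation–oxidation at low temperature should turn the aryllithium into the phenol before it can lose LiBr.

Step 6
Reactants: 7 5,7,8-trimethoxy-4-oxo-4H-chromene-3-carboxylic acid; 11 6-bromo-2,3-dimethoxyphenol
Product: 13 6-bromo-2,3-dimethoxyphenyl 5,7,8-trimethoxy-4-oxo-4H-chromene-3-carboxylate, via 5,7,8-trimethoxy-4-oxo-4H-chromene-3-carbonyl chloride 12 (not isolated)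
Conditions: (COCl)2, cat. DMF, CH2Cl2, 0 °C → rt, evaporate; then 11, Et3N, cat. DMAP, CH2Cl2, 0 °C → rt
Reagents that add atoms: none
Why: Acylation of a phenol by an acid chloride is fast enough at 0 °C that the hindered phenol should be esterified before any reversible conjugate addition at C2 matters.

Step 7
Reactants: 13 6-bromo-2,3-dimethoxyphenyl 5,7,8-trimethoxy-4-oxo-4H-chromene-3-carboxylate
Product: 14 3,4,8,10,11-pentamethoxy-6H,7H-chromeno[4,3-b]chromene-6,7-dione (the lactone between O2' and the C3 carboxyl of the 2-aryl chromone)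
Conditions: Pd(OAc)2 (10 mol%), PCy3·HBF4 (20 mol%), K2CO3, PivOH (30 mol%), DMA, 120 °C, Ar
Reagents that add atoms: none
Why: Zerovalent palladium formed from Pd(OAc)2 and PCy3 should insert into the C1'–Br bond, and rotation of the aryl ester into its cisoid conformer then places the arylpalladium over C2–H. Pivalate-assisted concerted metalation–deprotonation should cleave this C–H bond, the most acidic of the chromone and further acidified by the C3 ester, to give a seven-membered palladacycle; a Heck-type insertion across C2=C3 followed by base-assisted elimination through the palladium enolate would lead to the same product. Reductive elimination forms C2–C1' and closes the six-membered lactone ring, formally a 6-endo closure with respect to C2=C3. The closest known reactions are the palladium-catalysed intramolecular direct arylation of aryl esters to biaryl lactones (6H-benzo[c]chromen-6-ones) and the palladium-catalysed C2 arylation of chromones. No stereocentre is formed. The step needs site selectivity, which the tether secures because C3 is blocked, only C2–H is within reach of C1', and the bromine fixes the ring-B carbon; it also needs the ester to outlive the base, which anhydrous carbonate and a bulky electron-rich phosphine should allow.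

Step 8
Reactants: 14 3,4,8,10,11-pentamethoxy-6H,7H-chromeno[4,3-b]chromene-6,7-dione
Product: 16 benzyl 5,7,8-trimethoxy-4-oxo-2-(2,3,4-trimethoxyphenyl)-4H-chromene-3-carboxylate, via sodium phenoxide of the benzyl ester 15 (not isolated)
Conditions: NaH, BnOH (excess), THF, 0 °C (gives NaOCH2Ph); add 14, 0 °C → rt; then MeI, DMF, rt
Reagents that add atoms: benzyl alcohol (as its sodium alkoxide), OCc1ccccc1; iodomethane, CI
Why: Alkoxide transesterification opens the aryl lactone as in ring-opening alkylations of coumarins and biaryl lactones, and Williamson methylation caps the released 2'-phenoxide before any acid is freed, so that relactonisation and closure by the wrong phenol are excluded; in the presence of free alcohol an addition at C2 can revert, and the benzyl ester with intact pyranone ring should be the favoured open form.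

Step 9
Reactants: 16 benzyl 5,7,8-trimethoxy-4-oxo-2-(2,3,4-trimethoxyphenyl)-4H-chromene-3-carboxylate
Product: 17 5,7,8-trimethoxy-4-oxo-2-(2,3,4-trimethoxyphenyl)-4H-chromene-3-carboxylic acid
Conditions: H2 (1 atm), 10% Pd/C, EtOAc, rt
Reagents that add atoms: none
Why: Hydrogenolysis of a benzyl ester is neutral and much faster than reduction of the tetrasubstituted C2=C3 bond, so the acid is freed without a nucleophile touching C2.

Step 10
Reactants: 17 5,7,8-trimethoxy-4-oxo-2-(2,3,4-trimethoxyphenyl)-4H-chromene-3-carboxylic acid
Product: 18 2',3',4',5,7,8-hexamethoxyflavone (5,7,8-trimethoxy-2-(2,3,4-trimethoxyphenyl)-4H-chromen-4-one)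
Conditions: Ag2CO3 (10 mol%), AcOH (cat.), DMSO, 120 °C
Reagents that add atoms: none
Why: Silver-catalysed protodecarboxylation works best on carboxylic acids flanked on both sides, here by the C4 carbonyl and the C2 aryl group, and the C3–silver species is protonated to leave C3–H with the pyranone ring untouched.

**Compound list**

1 | 3,4,5-trimethoxyphenol | COc1cc(O)cc(OC)c1OC | starting material
2 | 1,2,3,5-tetramethoxybenzene | COc1cc(OC)c(OC)c(OC)c1 | intermediate
3 | 1-(2,3,4,6-tetramethoxyphenyl)ethanone | CC(=O)c1c(OC)c(OC)c(OC)cc1OC | intermediate (not isolated)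
4 | 1-(2-hydroxy-3,4,6-trimethoxyphenyl)ethanone | CC(=O)c1c(O)c(OC)c(OC)cc1OC | intermediate
5 | [(5,7,8-trimethoxy-4-oxo-4H-chromen-3-yl)methylidene]dimethyliminium chloride | C[N+](C)=Cc1coc2c(OC)c(OC)cc(OC)c2c1=O.[Cl-] | intermediate (not isolated)
6 | 5,7,8-trimethoxy-4-oxo-4H-chromene-3-carbaldehyde | O=Cc1coc2c(OC)c(OC)cc(OC)c2c1=O | intermediate
7 | 5,7,8-trimethoxy-4-oxo-4H-chromene-3-carboxylic acid | OC(=O)c1coc2c(OC)c(OC)cc(OC)c2c1=O | intermediate
8 | 4-bromo-1,2-dimethoxybenzene | COc1ccc(Br)cc1OC | starting material
9 | (6-bromo-2,3-dimethoxyphenyl)lithium | [Li]c1c(Br)ccc(OC)c1OC | intermediate (not isolated)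
10 | dimethyl (6-bromo-2,3-dimethoxyphenyl)boronate | COB(OC)c1c(Br)ccc(OC)c1OC | intermediate (not isolated)
11 | 6-bromo-2,3-dimethoxyphenol | COc1ccc(Br)c(O)c1OC | intermediate
12 | 5,7,8-trimethoxy-4-oxo-4H-chromene-3-carbonyl chloride | O=C(Cl)c1coc2c(OC)c(OC)cc(OC)c2c1=O | intermediate (not isolated)
13 | 6-bromo-2,3-dimethoxyphenyl 5,7,8-trimethoxy-4-oxo-4H-chromene-3-carboxylate | COc1ccc(Br)c(OC(=O)c2coc3c(OC)c(OC)cc(OC)c3c2=O)c1OC | intermediate
14 | 3,4,8,10,11-pentamethoxy-6H,7H-chromeno[4,3-b]chromene-6,7-dione | COc1ccc2c(c1OC)OC(=O)c1c-2oc2c(OC)c(OC)cc(OC)c2c1=O | intermediate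
15 | sodium 6-[3-(benzyloxycarbonyl)-5,7,8-trimethoxy-4-oxo-4H-chromen-2-yl]-2,3-dimethoxyphenolate | [Na+].[O-]c1c(OC)c(OC)ccc1-c1oc2c(OC)c(OC)cc(OC)c2c(=O)c1C(=O)OCc1ccccc1 | intermediate (not isolated)
16 | benzyl 5,7,8-trimethoxy-4-oxo-2-(2,3,4-trimethoxyphenyl)-4H-chromene-3-carboxylate | COc1ccc(-c2oc3c(OC)c(OC)cc(OC)c3c(=O)c2C(=O)OCc2ccccc2)c(OC)c1OC | intermediate
17 | 5,7,8-trimethoxy-4-oxo-2-(2,3,4-trimethoxyphenyl)-4H-chromene-3-carboxylic acid | COc1ccc(-c2oc3c(OC)c(OC)cc(OC)c3c(=O)c2C(=O)O)c(OC)c1OC | intermediate
18 | 2',3',4',5,7,8-hexamethoxyflavone | COc1ccc(-c2cc(=O)c3c(OC)cc(OC)c(OC)c3o2)c(OC)c1OC | target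

**Step count**

Total: 10 steps. Longest linear sequence: 9 steps (steps 1–4 and 6–10 from compound 1); step 5 supplies the ring-B partner for step 6.

**Steps most likely to fail**

1. Step 7. The aryl ester may stay in its transoid conformer, so that protodebromination or carbonate-induced cleavage of the activated ester outruns palladation of C2–H. The fallback leaves the tether idea and sets out from acetophenone 4. Claisen–Schmidt condensation of 4 with commercial 2,3,4-trimethoxybenzaldehyde (KOH, EtOH, rt) should give the chalcone (E)-1-(2-hydroxy-3,4,6-trimethoxyphenyl)-3-(2,3,4-trimethoxyphenyl)prop-2-en-1-one F1. Oxidative cyclisation of F1 with catalytic I2 in DMSO at 130 °C should then give the flavone, so the fallback returns to the route at 18.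

2. Step 8. The alkoxide may add at C2 instead of the lactone carbonyl, which opens the pyranone ring and lets the ring-A phenoxide be methylated. The fallback sets out from lactone 14 and gives up the selective opening. Hot KOH in aqueous EtOH followed by acidification should hydrolyse both rings and decarboxylate to 1-(2-hydroxy-3,4-dimethoxyphenyl)-3-(2-hydroxy-3,4,6-trimethoxyphenyl)propane-1,3-dione F2. Cyclodehydration (AcOH, cat. H2SO4, 100 °C) should close the ring-A phenol onto the ring-B carbonyl, which is less hindered and less deactivated than the doubly ortho-substituted ring-A carbonyl, to give 2-(2-hydroxy-3,4-dimethoxyphenyl)-5,7,8-trimethoxy-4H-chromen-4-one F3. Methylation of F3 (MeI, K2CO3, acetone) returns to the route at 18.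

3. Step 10. The vinylogous carboxylate may resist silver-mediated loss of CO2 and the acid may be recovered. The fallback sets out from acid 17 and uses hydrolytic ring opening instead. Warm aqueous NaOH should add hydroxide at C2 and open the pyranone ring, and the β-keto acid should lose CO2 on acidification to give 1-(2-hydroxy-3,4,6-trimethoxyphenyl)-3-(2,3,4-trimethoxyphenyl)propane-1,3-dione F4. F4 has only the ring-A phenol free, so cyclodehydration (AcOH, cat. H2SO4, 100 °C) can only return to the route at 18.

**Further compounds**

F1 | step 7 | (E)-1-(2-hydroxy-3,4,6-trimethoxyphenyl)-3-(2,3,4-trimethoxyphenyl)prop-2-en-1-one | COc1ccc(/C=C/C(=O)c2c(O)c(OC)c(OC)cc2OC)c(OC)c1OC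
F2 | step 8 | 1-(2-hydroxy-3,4-dimethoxyphenyl)-3-(2-hydroxy-3,4,6-trimethoxyphenyl)propane-1,3-dione | COc1ccc(C(=O)CC(=O)c2c(O)c(OC)c(OC)cc2OC)c(O)c1OC
F3 | step 8 | 2-(2-hydroxy-3,4-dimethoxyphenyl)-5,7,8-trimethoxy-4H-chromen-4-one | COc1ccc(-c2cc(=O)c3c(OC)cc(OC)c(OC)c3o2)c(O)c1OC
F4 | step 10 | 1-(2-hydroxy-3,4,6-trimethoxyphenyl)-3-(2,3,4-trimethoxyphenyl)propane-1,3-dione | COc1ccc(C(=O)CC(=O)c2c(O)c(OC)c(OC)cc2OC)c(OC)c1OC
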